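**Plan**

- Locants: quinone C1(=O), C2(OAc), C3(aryl), C4(=O), C5(H), C6(aryl). Retrosynthesis: remove the two phenol silyl groups and the acetyl group, then cut ring bonds C1–C2 and C3–C4 to give a C4 maleoyl unit (C1, C6, C5, C4) and a C2 oxygenated alkyne (C2, C3).
- Enabling feature: C1(=O)–C6(aryl)=C5(H)–C4(=O) can be stored as a strained 3-arylcyclobutene-1,2-dione (temporary C1–C4 bond). Cobalt opens this ring to a five-membered maleoylcobalt metallacycle, and C2(O)=C3(aryl) is a polarised silyl ynol ether.
- Forward: squarate + aryllithium, then hydride and acid, gives the arylcyclobutenedione and from it the maleoylcobalt complex; an arylacetylene gives the silyl ynol ether; a cobalt-mediated [4+2] annulation closes the quinone ring, the only ring made.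
- End game: acetylation of the single free (quinone) hydroxyl, then removal of the aryl silyl ethers under acidic fluoride.
- Stereochemistry: the target has no stereocentre; the racemic carbinol centres of the early four-membered-ring intermediates are erased in step 2.

Key step: step 5

Remark on the chemistry: the two aryl tert-butyldimethylsilyl ethers, diisopropyl squarate and ClCo(PPh3)3 are taken as purchased.

**Step 1**
Reactants: 1 (4-bromophenoxy)(tert-butyl)dimethylsilane; 2 diisopropyl squarate
Product: 4 racemic 4-[4-(tert-butyldimethylsilyloxy)phenyl]-4-hydroxy-2,3-diisopropoxycyclobut-2-en-1-one, via aryllithium 3 (not isolated)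
Conditions: 1, n-BuLi, THF, −78 °C; then 2, THF, −78 °C; sat. aq. NH4Cl
Reagents that add atoms: none
Why: Bromine–lithium exchange followed by 1,2-addition of the aryllithium to one carbonyl of the squarate ester (standard squarate mono-addition) should give the tertiary carbinol, formed racemic and erased in step 2.

**Step 2**
Reactants: 4 racemic 4-aryl-4-hydroxy-2,3-diisopropoxycyclobutenone
Product: 6 3-[4-(tert-butyldimethylsilyloxy)phenyl]cyclobut-3-ene-1,2-dione, via cyclobutenediol 5 (not isolated)
Conditions: i-Bu2AlH (2.5 equiv), CH2Cl2, −78 °C; then 2 M HCl, THF, 0 °C → rt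
Reagents that add atoms: water, O
Why: 1,2-Reduction of the remaining vinylogous-ester carbonyl and two acid-promoted allylic transpositions of the Stork–Danheiser type (each carbinol ionises to an isopropoxy-stabilised allyl cation that water converts into a carbonyl) should turn both enol-ether carbons into the dione and leave aryl and H on the ring alkene, while the aryl silyl ether tolerates brief dilute acid.

**Step 3**
Reactants: 6 3-arylcyclobutene-1,2-dione
Product: 8 chloro(dimethylglyoxime)(pyridine){2-[4-(tert-butyldimethylsilyloxy)phenyl]but-2-ene-1,4-dioyl}cobalt, via bis(triphenylphosphine)maleoylcobalt chloride 7 (not isolated)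
Conditions: ClCo(PPh3)3 (1.1 equiv), benzene, rt; then dimethylglyoxime, pyridine, rt
Reagents that add atoms: chlorotris(triphenylphosphine)cobalt, Cl[Co-3]([P+](c1ccccc1)(c1ccccc1)c1ccccc1)([P+](c1ccccc1)(c1ccccc1)c1ccccc1)[P+](c1ccccc1)(c1ccccc1)c1ccccc1; dimethylglyoxime, CC(=NO)C(C)=NO; pyridine, c1ccncc1
Why: Oxidative addition of univalent cobalt into the strained C(O)–C(O) bond of the cyclobutenedione should give the five-membered maleoyl metallacycle of trivalent cobalt, and ligand exchange of the phosphines for dimethylglyoxime and pyridine gives the air-stable complex that is more reactive toward alkynes (C–C bond activation of cyclobutenediones, then ligand substitution).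

**Step 4**
Reactants: 9 tert-butyl(4-ethynylphenoxy)dimethylsilane
Product: 12 tert-butyldimethyl{4-[(triisopropylsilyloxy)ethynyl]phenoxy}silane, via lithium acetylide 10 (not isolated), via lithium ynolate 11 (not isolated)
Conditions: n-BuLi, THF, −78 °C; t-BuOOLi (from t-BuOOH, LiN(SiMe3)2), −78 → 0 °C; i-Pr3SiOTf, −78 °C → rt
Reagents that add atoms: lithium tert-butyl peroxide, [Li]OOC(C)(C)C; triisopropylsilyl triflate, CC(C)[Si](C(C)C)(C(C)C)OS(=O)(=O)C(F)(F)F
Why: Electrophilic oxygen transfer from the lithium peroxide to the acetylide (acetylide-to-ynolate oxidation) and O-silylation of the ynolate by the bulky silyl triflate should give the silyl ynol ether.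

**Step 5**
Reactants: 8 maleoylcobalt dimethylglyoxime complex; 12 silyl ynol ether (1.5 equiv)
Product: 14 2-hydroxy-3,6-bis[4-(tert-butyldimethylsilyloxy)phenyl]-1,4-benzoquinone, via siloxyquinone 13 (not isolated)
Conditions: SnCl4 (1.1 equiv, Lewis-acid promoter), CH2Cl2, −78 → 0 °C; then AcOH, THF–H2O, rt
Reagents that add atoms: none
Why: SnCl4 should bind the more Lewis-basic acyl oxygen of 8 (the CH-side acyl, conjugated through CH=C to the electron-rich aryl group) and open a site on trivalent cobalt, so that the silyl ynol ether, whose aryl-bearing carbon is the nucleophilic terminus, inserts into that Co–acyl bond to give a seven-membered cobaltacycle with cobalt on the oxygen-bearing alkyne carbon. C–C reductive elimination then joins that carbon to the second acyl group and releases univalent cobalt, so both carbonyl–alkene bonds of the quinone form in one operation. The closest known reaction type is the cobalt-mediated [4+2] quinone annulation of maleoyl- and phthaloylcobalt complexes with alkynes under Lewis-acid activation. The six-membered quinone ring is closed by reductive elimination from the metallacycle (a metal-templated contraction from seven to six ring atoms), not by a polar exo or endo cyclisation. No stereocentre is formed. The step needs head-to-tail regioselectivity (alkyne aryl carbon to the CH-flanked carbonyl, which places the two aryl groups para); the matched polarity of the ynol ether and the activated acyl group and the lower steric demand at the CH-flanked acyl should secure it, and the mild acid work-up cleaves only the labile vinylogous silyl ester O–Si bond.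

**Step 6**
Reactants: 14 2-hydroxy-3,6-diaryl-1,4-benzoquinone
Product: 15 2-acetoxy-3,6-bis[4-(tert-butyldimethylsilyloxy)phenyl]-1,4-benzoquinone
Conditions: Ac2O, pyridine, CH2Cl2, 0 °C; cold dilute aq. citric acid work-up
Reagents that add atoms: acetic anhydride, CC(=O)OC(C)=O
Why: O-Acylation of the acidic vinylogous-acid hydroxyl, the only free hydroxyl in 14, should give the para-quinone enol acetate (standard acetylation of a hydroxyquinone).

**Step 7**
Reactants: 15 2-acetoxy-3,6-bis(silyloxyphenyl)-1,4-benzoquinone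
Product: 16 neonambiquinone A
Conditions: HF·pyridine (no added pyridine), THF, 0 °C → rt; pH 5 buffer work-up
Reagents that add atoms: none
Why: Fluoride cleavage of the aryl silyl ethers under acidic, non-nucleophilic conditions should free both phenols without hydrolysis or migration of the quinone acetate.

**Compound list**

1 | (4-bromophenoxy)(tert-butyl)dimethylsilane | CC(C)(C)[Si](C)(C)Oc1ccc(Br)cc1 | starting material
2 | diisopropyl squarate (3,4-diisopropoxycyclobut-3-ene-1,2-dione) | CC(C)OC1=C(OC(C)C)C(=O)C1=O | starting material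
3 | [4-(tert-butyldimethylsilyloxy)phenyl]lithium | [Li]c1ccc(O[Si](C)(C)C(C)(C)C)cc1 | intermediate
4 | racemic 4-[4-(tert-butyldimethylsilyloxy)phenyl]-4-hydroxy-2,3-diisopropoxycyclobut-2-en-1-one | CC(C)OC1=C(OC(C)C)C(O)(c2ccc(O[Si](C)(C)C(C)(C)C)cc2)C1=O | intermediate
5 | 1-[4-(tert-butyldimethylsilyloxy)phenyl]-3,4-diisopropoxycyclobut-3-ene-1,2-diol (racemic, cis/trans mixture) | CC(C)OC1=C(OC(C)C)C(O)(c2ccc(O[Si](C)(C)C(C)(C)C)cc2)C1O | intermediate
6 | 3-[4-(tert-butyldimethylsilyloxy)phenyl]cyclobut-3-ene-1,2-dione | O=C1C=C(c2ccc(O[Si](C)(C)C(C)(C)C)cc2)C1=O | intermediate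
7 | chlorobis(triphenylphosphine){2-[4-(tert-butyldimethylsilyloxy)phenyl]but-2-ene-1,4-dioyl}cobalt, CoCl(PPh3)2[C(O)CH=C(Ar)C(O)], five-membered cobaltacycle of trivalent cobalt | O=C1C=C(c2ccc(O[Si](C)(C)C(C)(C)C)cc2)C(=O)[Co-2]1(Cl)([P+](c2ccccc2)(c2ccccc2)c2ccccc2)[P+](c2ccccc2)(c2ccccc2)c2ccccc2 | intermediate
8 | chloro(dimethylglyoxime)(pyridine){2-[4-(tert-butyldimethylsilyloxy)phenyl]but-2-ene-1,4-dioyl}cobalt, CoCl(C5H5N)(C4H8N2O2)[C(O)CH=C(Ar)C(O)], trivalent cobalt | O=C1C=C(c2ccc(O[Si](C)(C)C(C)(C)C)cc2)C(=O)[Co-3]13(Cl)([n+]2ccccc2)[N+](O)=C(C)C(C)=[N+]3O | intermediate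
9 | tert-butyl(4-ethynylphenoxy)dimethylsilane | C#Cc1ccc(O[Si](C)(C)C(C)(C)C)cc1 | starting material
10 | lithium [4-(tert-butyldimethylsilyloxy)phenyl]acetylide | [Li]C#Cc1ccc(O[Si](C)(C)C(C)(C)C)cc1 | intermediate
11 | lithium 2-[4-(tert-butyldimethylsilyloxy)phenyl]ethynolate | [Li]OC#Cc1ccc(O[Si](C)(C)C(C)(C)C)cc1 | intermediate
12 | tert-butyldimethyl{4-[(triisopropylsilyloxy)ethynyl]phenoxy}silane | CC(C)[Si](OC#Cc1ccc(O[Si](C)(C)C(C)(C)C)cc1)(C(C)C)C(C)C | intermediate
13 | 3,6-bis[4-(tert-butyldimethylsilyloxy)phenyl]-2-(triisopropylsilyloxy)-1,4-benzoquinone | CC(C)[Si](OC1=C(c2ccc(O[Si](C)(C)C(C)(C)C)cc2)C(=O)C=C(c2ccc(O[Si](C)(C)C(C)(C)C)cc2)C1=O)(C(C)C)C(C)C | intermediate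
14 | 2-hydroxy-3,6-bis[4-(tert-butyldimethylsilyloxy)phenyl]-1,4-benzoquinone | OC1=C(c2ccc(O[Si](C)(C)C(C)(C)C)cc2)C(=O)C=C(c2ccc(O[Si](C)(C)C(C)(C)C)cc2)C1=O | intermediate
15 | 2-acetoxy-3,6-bis[4-(tert-butyldimethylsilyloxy)phenyl]-1,4-benzoquinone | CC(=O)OC1=C(c2ccc(O[Si](C)(C)C(C)(C)C)cc2)C(=O)C=C(c2ccc(O[Si](C)(C)C(C)(C)C)cc2)C1=O | intermediate
16 | neonambiquinone A (2-acetoxy-3,6-bis(4-hydroxyphenyl)-1,4-benzoquinone) | CC(=O)OC1=C(c2ccc(O)cc2)C(=O)C=C(c2ccc(O)cc2)C1=O | target

**Totals and risks**

Total step count: 7. Longest linear sequence: 6 steps (steps 1, 2, 3, 5, 6, 7); step 4 is the one-step side branch.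

Step 5 (most likely to fail). The alkyne may insert with the opposite orientation, placing the two aryl groups meta, or the Lewis acid may desilylate the ynol ether to a ketene before it engages cobalt. The fallback forms the same two ring bonds in two stages by a thermal cyclobutenone ring expansion; it sets out from 4 and 9 and comes back at 14. Hydroxycyclobutenone 4 is transposed with conc. HCl in CH2Cl2 to 3-[4-(tert-butyldimethylsilyloxy)phenyl]-4-isopropoxycyclobut-3-ene-1,2-dione F1. Alkyne 9 is converted by Markovnikov hydroiodination (NaI, Me3SiCl, H2O, MeCN) into tert-butyl[4-(1-iodoethenyl)phenoxy]dimethylsilane F2, and iodine–lithium exchange (t-BuLi, THF, −78 °C) gives 1-[4-(tert-butyldimethylsilyloxy)phenyl]ethenyllithium F3. F3 should add to the carbonyl of F1 that is not part of the vinylogous ester (the one next to the isopropoxy-bearing carbon) to give 2-[4-(tert-butyldimethylsilyloxy)phenyl]-4-{1-[4-(tert-butyldimethylsilyloxy)phenyl]ethenyl}-4-hydroxy-3-isopropoxycyclobut-2-en-1-one F4. Heating F4 in toluene at 110 °C should open the four-membered ring to a dienylketene that closes by 6π electrocyclisation and tautomerises to 3,6-bis[4-(tert-butyldimethylsilyloxy)phenyl]-2-isopropoxybenzene-1,4-diol F5. Oxidation with Ag2O gives 3,6-bis[4-(tert-butyldimethylsilyloxy)phenyl]-2-isopropoxy-1,4-benzoquinone F6, in which the aryl groups are para by construction. BCl3 in CH2Cl2 at −78 °C cleaves the isopropyl vinylogous ester and returns the route at 14.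

Step 4. Oxygen transfer from the peroxide to the aryl-conjugated acetylide may be incomplete or unselective, leaving too little ynolate for silylation. The fallback generates the ynolate without an oxidant, by carbenoid rearrangement; it sets out from 1 and comes back at 12 through 11. Bromide 1 is lithiated (n-BuLi, THF, −78 °C) and quenched with methyl chloroformate to give methyl 4-(tert-butyldimethylsilyloxy)benzoate F7. Kowalski ester homologation of F7 (LiCHBr2 from CH2Br2 and lithium 2,2,6,6-tetramethylpiperidide, −78 °C; then n-BuLi, warming) should give the same lithium ynolate 11, which is O-silylated with i-Pr3SiOTf as in step 4 to reach 12.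

Step 2. The hydride addition may stall on the aluminium alkoxide of 4, or the acid stage may be diverted by loss of the aryl silyl ether before both transpositions are complete. The fallback builds the four-membered ring by cycloaddition; it sets out from 9 and comes back at 6. Alkyne 9 should undergo [2+2] cycloaddition with dichloroketene (Cl3CCOCl, Zn–Cu couple, Et2O) to give 4,4-dichloro-3-[4-(tert-butyldimethylsilyloxy)phenyl]cyclobut-2-en-1-one F8. Hydrolysis of the geminal dichloride in warm aqueous H2SO4 gives the dione with loss of the silyl ether, 3-(4-hydroxyphenyl)cyclobut-3-ene-1,2-dione F9, and resilylation (TBSCl, imidazole, DMF) returns the route at 6.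

**Further compounds**

F1 | step 5 | 3-[4-(tert-butyldimethylsilyloxy)phenyl]-4-isopropoxycyclobut-3-ene-1,2-dione | CC(C)OC1=C(c2ccc(O[Si](C)(C)C(C)(C)C)cc2)C(=O)C1=O
F2 | step 5 | tert-butyl[4-(1-iodoethenyl)phenoxy]dimethylsilane | C=C(I)c1ccc(O[Si](C)(C)C(C)(C)C)cc1
F3 | step 5 | 1-[4-(tert-butyldimethylsilyloxy)phenyl]ethenyllithium | [Li]C(=C)c1ccc(O[Si](C)(C)C(C)(C)C)cc1
F4 | step 5 | 2-[4-(tert-butyldimethylsilyloxy)phenyl]-4-{1-[4-(tert-butyldimethylsilyloxy)phenyl]ethenyl}-4-hydroxy-3-isopropoxycyclobut-2-en-1-one (racemic) | CC(C)OC1=C(c2ccc(O[Si](C)(C)C(C)(C)C)cc2)C(=O)C1(O)C(=C)c1ccc(O[Si](C)(C)C(C)(C)C)cc1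
F5 | step 5 | 3,6-bis[4-(tert-butyldimethylsilyloxy)phenyl]-2-isopropoxybenzene-1,4-diol | CC(C)Oc1c(O)c(-c2ccc(O[Si](C)(C)C(C)(C)C)cc2)cc(O)c1-c1ccc(O[Si](C)(C)C(C)(C)C)cc1
F6 | step 5 | 3,6-bis[4-(tert-butyldimethylsilyloxy)phenyl]-2-isopropoxy-1,4-benzoquinone | CC(C)OC1=C(c2ccc(O[Si](C)(C)C(C)(C)C)cc2)C(=O)C=C(c2ccc(O[Si](C)(C)C(C)(C)C)cc2)C1=O
F7 | step 4 | methyl 4-(tert-butyldimethylsilyloxy)benzoate | COC(=O)c1ccc(O[Si](C)(C)C(C)(C)C)cc1
F8 | step 2 | 4,4-dichloro-3-[4-(tert-butyldimethylsilyloxy)phenyl]cyclobut-2-en-1-one | O=C1C=C(c2ccc(O[Si](C)(C)C(C)(C)C)cc2)C1(Cl)Cl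
F9 | step 2 | 3-(4-hydroxyphenyl)cyclobut-3-ene-1,2-dione | O=C1C=C(c2ccc(O)cc2)C1=O
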